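# Synthesis design for dryocrassin ABBA (21)

Ring B numbering used throughout: C1 carries the central CH2, C2 an oxygen, C3 the outer CH2, C4 an oxygen, C5 the butyryl group, C6 an oxygen.

## The problem

Dryocrassin ABBA (21) is a linear tetramer: two butyrylphloroglucinol rings (rings B) share a central CH2, and each carries on C3 an outer CH2 that ends in a ring A, the enolised 2-acetyl-4,4-dimethylcyclohexane-1,3,5-trione of acetylfilicinic acid. The molecule has no stereocentre, so the task is one of position, not of configuration. Every carbon of ring B is substituted, with oxygen on C2, C4 and C6 and three different carbon groups between them. Classical phloroglucinol chemistry cannot tell these positions apart: electrophilic substitution and one-carbon bridging of two different partners give statistical mixtures of homo- and hetero-coupled products. The CH2 bridges are the fragile part. Each is the adduct of a quinone methide and an enol, so it reverts and exchanges partners in base and is cleaved by strong acid. The free polyphenol and the β-triketone of ring A are easily oxidised and chelated, so rough steps must precede the arrival of the rings A. The feature that invites a ring-forming answer is the 1,3,5-oxygen pattern of ring B read across the bridge: C2–C1–CH2–C1'–C2' is a glutaric acid skeleton whose carboxyl carbons have become phenol carbons. The remaining four carbons of each ring are two two-carbon units with one oxygen each, that is, two different oxygenated alkynes.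

## Retrosynthesis

**21 ⇒ 17 + 19 (through 20).** The last bonds made are the two C–C bonds between each outer CH2 and the one unsubstituted carbon of a ring A. Cutting on this side of the outer CH2, not between CH2 and ring B, keeps the one-carbon unit on ring B, where the annulation can place it without ambiguity. Ring B then acts as the electrophile (a quinone methide formed by loss of methanol from a hydroxybenzyl methyl ether) and acetylfilicinic acid 19 as the nucleophile. Compound 19 has a single reactive ring carbon, so homo-coupling of the kind seen when two free phenols are bridged cannot occur. The cut removes 20 of the 43 carbons. The hexaphenol 20 is released from its silyl-protected form 17 by fluoride in the presence of 19 and is not isolated. The forward step must form and capture the quinone methide under buffered conditions in which finished bridges do not exchange.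

**17 ⇒ 16 ⇒ 13 + 14 ⇒ 12 ⇒ 11.** Next the two aryl–C(=O) bonds at C5 are cut. A Friedel–Crafts butyrylation would be the shortest way, but a 2,4,6-trioxygenated benzyl ether ionises under any Lewis acid, and the resulting cation would alkylate the free C5–H of a neighbouring molecule. The butyryl group is therefore introduced as a nucleophile–electrophile pair: the only ring C–H of 12 is brominated (13), exchanged for lithium, and acylated with the Weinreb amide 14 to give 16. The free phenol of 11 is silylated first (12) so that it neither quenches the aryllithium nor is oxidised by the brominating agent; this silyl group leaves together with the others in the last step. The ethyl ether at C6 is cleaved at the stage of 16 by a boron trihalide, assisted by chelation to the new ketone. At this point the other oxygen ortho to the ketone carries a bulky silyl group and does not compete, and no ring C–H remains to be alkylated. These operations add five carbons per ring and ask only for standard arene chemistry.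

**11 ⇒ 4 + 2 × 9 (key disconnection).** In each ring B the bonds C2–C3 and C4–C5 are cut, which is the retron of a cyclobutenone–ynol ether benzannulation. Ring atoms C1, C2, C5 and C6 come from a 3-ethoxycyclobutenone and C3 and C4 from a siloxyalkyne. Both rings and the central CH2 go back to one small precursor, the CH2-linked bis(cyclobutenone) 4, and two molecules of alkyne 9. The cut is preferred to any stepwise substitution of a preformed phloroglucinol because it gives the three oxygens in three different forms (OH, OEt, OSi) and places each carbon substituent at a defined position. The alkyne substituent was chosen as CH2OMe and not as plain methyl. A methyl group would allow a Friedel–Crafts acylation, but the outer bridge would then need late oxidation of an aryl methyl group in a molecule whose central diarylmethane CH2 has the weaker C–H bonds. Carrying the oxygen in from the alkyne removes that step. The forward reaction must run twice on one molecule, with the ynol ether adding to each vinylketene in one orientation.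

**4 ⇒ 1 + 2 (through 3); 9 ⇒ 5 + 6 (through 7 and 8); 19 ⇒ 18.** The bis(cyclobutenone) 4 is the double [2+2] adduct of the bis(ketene) 3 and ethoxyacetylene 2, and 3 is the double dehydrochlorination product of glutaryl dichloride 1. Alkyne 9 comes from methyl propargyl ether 5 by oxidation of its acetylide 7 to the ynolate 8 and O-silylation with chlorosilane 6. Acetylfilicinic acid 19 is the geminal C-dimethylation product of 2,4,6-trihydroxyacetophenone 18. All five starting materials (1, 2, 5, 6, 18) and the amide 14 are commercial.

## Roads not taken

**Alternative 1:** The cut is made in each ring A, at the two bonds from the acetyl-bearing carbon to its neighbouring ring carbonyls. In the forward step a strong Lewis acid makes each cyclic anhydride ring of the bis(pyrantrione) A3 acylate isopropenyl acetate A2 twice at the same carbon. This closes both rings A and delivers the acetyl group, giving hexa-O-methyl dryocrassin ABBA A1.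
- Merits: the reaction type is established for six-membered cyclic anhydrides and 2-acyl-1,3-diones, and the bridge carbons are already in place. No late intermolecular union is needed, and in this respect the road is better than the chosen one.
- Weak points: A3 is a 3-oxoglutaric anhydride with a quaternary carbon on one side and an enolisable benzylic CH on the other, prone to ring opening and decarboxylation. It would have to be built twice on an already hexasubstituted BB core. The strong Lewis acid meets six aryl methyl ethers and two aryl ketones. All six O-methyl groups must then be removed from A1, after the acid-sensitive bridges exist.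
- Comparison: this road spends its key step on ring A, which is available in one step as 19. The chosen plan answers with convergence and a last step that needs no ether cleavage on the tetramer; its cost is the quinone methide union of step 9.

**Alternative 2:** The cut is again in ring A, now as the retron of a cyclobutenone–siloxyalkyne annulation. Heating the bis(2-benzyl-3-ethoxy-4,4-dimethylcyclobutenone) A6 with (triisopropylsiloxy)ethyne A5 would give the bis(dienone) A4. The geminal dimethyl carbon blocks aromatisation, so the filicinic oxidation pattern appears directly.
- Merits: it is the same reaction family as the chosen key step and equally well founded mechanistically. The two ring A oxygens emerge differentiated, and the bridges are in place.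
- Weak points: A4 lacks both acetyl groups, so each ring A still needs a C-acylation. A6 presupposes the complete BB core, with its butyryl ketones exposed to ketene chemistry. A4 carries six methyl, two ethyl and two silyl ethers to be removed on the finished skeleton.
- Comparison: on precedent the two roads are level. The chosen plan runs the annulation first, on a C13 precursor made in one step, so that failure costs little. It also uses the annulation on ring B, where positional control is hard to obtain otherwise, and not on ring A, where it is not needed.

**Alternative 3:** The cut is at one aryl C–O and one aryl C–C(=O) bond per ring B. A fluoride source turns the bis(silylaryl triflate) A9 into an aryne at each ring, and butanoic acid A8 adds across each triple bond to give the BB core tetramethyl ether A7.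
- Merits: the butyryl group and the adjacent hydroxyl are installed together, with orientation set by the methoxy group next to the aryne. The free ring C–H that A7 retains is the classical site for one-carbon bridging to ring A, and that bridging is better tested than step 9.
- Weak points: no ring is formed. A9 needs several steps per ring on a phloroglucinol ether, so the aryne step replaces a butyrylation that is trivial on the free phenol. The orientation rests on one methoxy group against a bulky ortho benzyl substituent. Four methyl ethers remain, and the outer bridge must be made by a coupling that does not distinguish partners.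
- Comparison: to the BB stage this road is probably no longer than the chosen one. The chosen plan's advantage is that the outer carbon is already in place and the final coupling is unambiguous.

Key step: step 3

Remark on the chemistry: 19 and 21 are written as single enol tautomers of rapidly equilibrating mixtures; 21 has no stereocentre.

## Route

Step 1
Reactants: 1 pentanedioyl dichloride (glutaryl dichloride); 2 ethoxyethyne (ethoxyacetylene)
Product: 4 4,4'-methylenebis(3-ethoxycyclobut-2-en-1-one) (meso and racemic diastereomers), via penta-1,4-diene-1,5-dione 3 (not isolated)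
Conditions: Et3N (2.4 equiv), 2 (5 equiv), Et2O, slow addition of 1, 0 °C → rt
Reagents that add atoms: none
Why: Dehydrochlorination of each acyl chloride end gives an alkylketene that the electron-rich alkyne traps in a regioselective [2+2] cycloaddition (ketene carbonyl carbon to the unsubstituted alkyne carbon), the known route to 4-alkyl-3-ethoxycyclobutenones; slow addition keeps the ketene concentration low, and the two stereocentres form without control and are erased in step 3.

Step 2
Reactants: 5 3-methoxyprop-1-yne (methyl propargyl ether); 6 chlorotriisopropylsilane
Product: 9 3-methoxy-1-(triisopropylsilyloxy)prop-1-yne, via lithium 3-methoxyprop-1-yn-1-ide 7 (not isolated), via lithium 3-methoxyprop-1-yn-1-olate 8 (not isolated)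
Conditions: n-BuLi, THF, –78 °C; LiOOt-Bu (from t-BuOOH and LiN(SiMe3)2), –78 → 0 °C; 6, –78 °C → rt
Reagents that add atoms: tert-butyl hydroperoxide CC(C)(C)OO
Why: Oxygen transfer from the lithium peroxide to the acetylide gives the ynolate, which the bulky chlorosilane silylates on oxygen (acetylide oxidation route to siloxyalkynes); the propargylic methoxide is a poor leaving group, so the ynolate should persist at or below 0 °C.

Step 3
Reactants: 4 4,4'-methylenebis(3-ethoxycyclobut-2-en-1-one); 9 3-methoxy-1-(triisopropylsilyloxy)prop-1-yne (two molecules)
Product: 11 bis[6-ethoxy-2-hydroxy-3-(methoxymethyl)-4-(triisopropylsilyloxy)phenyl]methane, via (3Z,6Z)-3,7-diethoxynona-1,3,6,8-tetraene-1,9-dione 10 (not isolated)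
Conditions: 9 (3 equiv), toluene (0.05 M), 80 → 110 °C, sealed tube, argon
Reagents that add atoms: none
Why: Proposed new method: the closest known reaction type is the Danheiser benzannulation of one cyclobutenone with a siloxyalkyne to a resorcinol monosilyl ether; here it must run twice on a CH2-linked bis(3-alkoxy-4-alkylcyclobutenone), a substrate class not yet used. Each four-membered ring of 4 opens thermally (four-electron electrocyclic opening, the 4-substituent turning outward) to the 3-ethoxyvinylketene unit of 10; alkyne 9 adds to the ketene C=C in a [2+2] cycloaddition, a second four-electron opening gives a dienylketene, and each benzene ring closes by thermal six-electron (disrotatory) electrocyclisation between the ketene carbon and the carbon carrying the central CH2, followed by tautomerisation to the phenol. The net result per ring is two new bonds, C2–C3 (phenol carbon to the methoxymethyl-bearing carbon) and C4–C5 (siloxy carbon to the C–H carbon), with the alkyne inserted into the former C1–C2 bond of the cyclobutenone. No stereocentre is formed, and the two stereocentres of 4 become sp2 carbons, so both diastereomers converge on one product. The selectivity needed is the orientation of the [2+2] step: the alkyne carbon remote from oxygen is the nucleophilic one and bonds to the electrophilic ketene carbonyl carbon, which puts CH2OMe ortho and the siloxy group meta to the new OH; this polarisation is intrinsic to the ynol ether. The ethoxy group also ends meta to the OH, so the three oxygens appear as OH, OEt and OSi(i-Pr)3 and the only ring C–H is the one reserved for the butyryl group. Excess 9 and dilution are used so that each ketene meets the alkyne before it can acylate a product phenol or another ketene.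

Step 4
Reactants: 11 bis[6-ethoxy-2-hydroxy-3-(methoxymethyl)-4-(triisopropylsilyloxy)phenyl]methane
Product: 12 bis[2-(tert-butyldimethylsilyloxy)-6-ethoxy-3-(methoxymethyl)-4-(triisopropylsilyloxy)phenyl]methane
Conditions: TBSCl, imidazole, DMAP (cat.), DMF, rt → 40 °C
Reagents that add atoms: tert-butylchlorodimethylsilane CC(C)(C)[Si](C)(C)Cl
Why: Standard silylation of a hindered phenol; a silyl triflate is avoided because it could ionise the electron-rich benzylic methyl ether, and the mask keeps the phenol from quenching the aryllithium of step 6 and from oxidation in step 5.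

Step 5
Reactants: 12 bis[2-(tert-butyldimethylsilyloxy)-6-ethoxy-3-(methoxymethyl)-4-(triisopropylsilyloxy)phenyl]methane
Product: 13 bis[5-bromo-2-(tert-butyldimethylsilyloxy)-6-ethoxy-3-(methoxymethyl)-4-(triisopropylsilyloxy)phenyl]methane
Conditions: NBS (2.1 equiv), NaHCO3, MeCN, 0 °C, dark
Reagents that add atoms: N-bromosuccinimide O=C1CCC(=O)N1Br
Why: Electrophilic aromatic bromination at the only ring C–H, which is activated by three oxygen substituents; polar solvent, a base and darkness keep the reaction ionic and away from the benzylic positions.

Step 6
Reactants: 13 bis[5-bromo-2-(tert-butyldimethylsilyloxy)-6-ethoxy-3-(methoxymethyl)-4-(triisopropylsilyloxy)phenyl]methane; 14 N-methoxy-N-methylbutanamide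
Product: 16 bis[5-butanoyl-2-(tert-butyldimethylsilyloxy)-6-ethoxy-3-(methoxymethyl)-4-(triisopropylsilyloxy)phenyl]methane, via dilithio species 15 (not isolated)
Conditions: t-BuLi (4.4 equiv), THF, –78 °C; 14 (3 equiv), –78 → –20 °C; aq. NH4Cl
Reagents that add atoms: none
Why: Bromine–lithium exchange followed by Weinreb ketone synthesis; the chelated tetrahedral adduct prevents over-addition, and the low temperature suppresses 1,3-migration of the ortho triisopropylsilyl group from oxygen to carbon.

Step 7
Reactants: 16 bis[5-butanoyl-2-(tert-butyldimethylsilyloxy)-6-ethoxy-3-(methoxymethyl)-4-(triisopropylsilyloxy)phenyl]methane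
Product: 17 bis[5-butanoyl-2-(tert-butyldimethylsilyloxy)-6-hydroxy-3-(methoxymethyl)-4-(triisopropylsilyloxy)phenyl]methane
Conditions: BCl3 (6 equiv), CH2Cl2, –78 → 0 °C; MeOH quench, then aq. NaHCO3
Reagents that add atoms: none
Why: Chelation-assisted dealkylation of an aryl alkyl ether ortho to a ketone: boron bridges the carbonyl and ethoxy oxygens and chloride removes the ethyl group, while the other ortho oxygen carries a bulky silyl group and does not chelate; no ring C–H is left to be alkylated, and any benzylic chloride formed from CH2OMe should revert to the methyl ether in the methanol quench.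

Step 8
Reactants: 18 1-(2,4,6-trihydroxyphenyl)ethan-1-one (2,4,6-trihydroxyacetophenone)
Product: 19 2-acetyl-3,5-dihydroxy-6,6-dimethylcyclohexa-2,4-dien-1-one (acetylfilicinic acid)
Conditions: NaOMe (3.5 equiv), MeI (2.2 equiv), MeOH, 0 °C → rt; aq. HCl
Reagents that add atoms: iodomethane CI
Why: Known C-methylation of an acylphloroglucinol polyanion; the second methyl group enters at the same ring carbon and gives the dearomatised geminal dimethyl trione, which is separated from under- and over-methylated material.

Step 9
Reactants: 17 bis[5-butanoyl-2-(tert-butyldimethylsilyloxy)-6-hydroxy-3-(methoxymethyl)-4-(triisopropylsilyloxy)phenyl]methane; 19 acetylfilicinic acid (two molecules)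
Product: 21 dryocrassin ABBA, via bis[5-butanoyl-2,4,6-trihydroxy-3-(methoxymethyl)phenyl]methane 20 (not isolated)
Conditions: 19 (3 equiv), Bu4NF (5 equiv), THF, 0 → 50 °C; cold dilute aq. HCl work-up
Reagents that add atoms: none
Why: Fluoride removes the four aryl silyl groups; each hydroxybenzyl methyl ether of 20 then loses methanol to a quinone methide, which the enolate of 19 captures at its only unsubstituted ring carbon (quinone methide Michael addition of a cyclic 1,3-dicarbonyl compound). Excess 19 buffers the medium and outcompetes quinone methide dimerisation; no stereocentre is formed.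

## Compound list

1 | pentanedioyl dichloride (glutaryl dichloride) | O=C(Cl)CCCC(Cl)=O | starting material
2 | ethoxyethyne (ethoxyacetylene) | CCOC#C | starting material
3 | penta-1,4-diene-1,5-dione (bis(ketene)) | O=C=CCC=C=O | intermediate (not isolated)
4 | 4,4'-methylenebis(3-ethoxycyclobut-2-en-1-one), mixture of meso and racemic diastereomers | CCOC1=CC(=O)C1CC1C(=O)C=C1OCC | intermediate
5 | 3-methoxyprop-1-yne | C#CCOC | starting material
6 | chlorotriisopropylsilane | CC(C)[Si](Cl)(C(C)C)C(C)C | starting material
7 | lithium 3-methoxyprop-1-yn-1-ide | [Li]C#CCOC | intermediate (not isolated)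
8 | lithium 3-methoxyprop-1-yn-1-olate | [Li+].[O-]C#CCOC | intermediate (not isolated)
9 | 3-methoxy-1-(triisopropylsilyloxy)prop-1-yne | COCC#CO[Si](C(C)C)(C(C)C)C(C)C | intermediate
10 | (3Z,6Z)-3,7-diethoxynona-1,3,6,8-tetraene-1,9-dione (bis(vinylketene)) | O=C=C/C(OCC)=C/C/C=C(OCC)/C=C=O | intermediate (not isolated)
11 | bis[6-ethoxy-2-hydroxy-3-(methoxymethyl)-4-(triisopropylsilyloxy)phenyl]methane | CCOc1cc(O[Si](C(C)C)(C(C)C)C(C)C)c(COC)c(O)c1Cc1c(O)c(COC)c(O[Si](C(C)C)(C(C)C)C(C)C)cc1OCC | intermediate
12 | bis[2-(tert-butyldimethylsilyloxy)-6-ethoxy-3-(methoxymethyl)-4-(triisopropylsilyloxy)phenyl]methane | CCOc1cc(O[Si](C(C)C)(C(C)C)C(C)C)c(COC)c(O[Si](C)(C)C(C)(C)C)c1Cc1c(O[Si](C)(C)C(C)(C)C)c(COC)c(O[Si](C(C)C)(C(C)C)C(C)C)cc1OCC | intermediate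
13 | bis[5-bromo-2-(tert-butyldimethylsilyloxy)-6-ethoxy-3-(methoxymethyl)-4-(triisopropylsilyloxy)phenyl]methane | CCOc1c(Br)c(O[Si](C(C)C)(C(C)C)C(C)C)c(COC)c(O[Si](C)(C)C(C)(C)C)c1Cc1c(O[Si](C)(C)C(C)(C)C)c(COC)c(O[Si](C(C)C)(C(C)C)C(C)C)c(Br)c1OCC | intermediate
14 | N-methoxy-N-methylbutanamide | CCCC(=O)N(C)OC | starting material
15 | bis[2-(tert-butyldimethylsilyloxy)-6-ethoxy-5-lithio-3-(methoxymethyl)-4-(triisopropylsilyloxy)phenyl]methane | CCOc1c([Li])c(O[Si](C(C)C)(C(C)C)C(C)C)c(COC)c(O[Si](C)(C)C(C)(C)C)c1Cc1c(O[Si](C)(C)C(C)(C)C)c(COC)c(O[Si](C(C)C)(C(C)C)C(C)C)c([Li])c1OCC | intermediate (not isolated)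
16 | bis[5-butanoyl-2-(tert-butyldimethylsilyloxy)-6-ethoxy-3-(methoxymethyl)-4-(triisopropylsilyloxy)phenyl]methane | CCCC(=O)c1c(OCC)c(Cc2c(OCC)c(C(=O)CCC)c(O[Si](C(C)C)(C(C)C)C(C)C)c(COC)c2O[Si](C)(C)C(C)(C)C)c(O[Si](C)(C)C(C)(C)C)c(COC)c1O[Si](C(C)C)(C(C)C)C(C)C | intermediate
17 | bis[5-butanoyl-2-(tert-butyldimethylsilyloxy)-6-hydroxy-3-(methoxymethyl)-4-(triisopropylsilyloxy)phenyl]methane | CCCC(=O)c1c(O)c(Cc2c(O)c(C(=O)CCC)c(O[Si](C(C)C)(C(C)C)C(C)C)c(COC)c2O[Si](C)(C)C(C)(C)C)c(O[Si](C)(C)C(C)(C)C)c(COC)c1O[Si](C(C)C)(C(C)C)C(C)C | intermediate
18 | 1-(2,4,6-trihydroxyphenyl)ethan-1-one | CC(=O)c1c(O)cc(O)cc1O | starting material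
19 | 2-acetyl-3,5-dihydroxy-6,6-dimethylcyclohexa-2,4-dien-1-one (acetylfilicinic acid, one enol tautomer) | CC(=O)C1=C(O)C=C(O)C(C)(C)C1=O | intermediate
20 | bis[5-butanoyl-2,4,6-trihydroxy-3-(methoxymethyl)phenyl]methane | CCCC(=O)c1c(O)c(Cc2c(O)c(C(=O)CCC)c(O)c(COC)c2O)c(O)c(COC)c1O | intermediate (not isolated)
21 | dryocrassin ABBA (achiral; one enol tautomer of each ring A) | CCCC(=O)c1c(O)c(CC2=C(O)C(C)(C)C(=O)C(C(C)=O)=C2O)c(O)c(Cc2c(O)c(CC3=C(O)C(C)(C)C(=O)C(C(C)=O)=C3O)c(O)c(C(=O)CCC)c2O)c1O | target

## Step count and risk

Total: 9 steps. Longest linear sequence: 7 steps (1 → 4 → 11 → 12 → 13 → 16 → 17 → 21; the branch from 5 is equally long).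

**Step 3 (key step, proposed new method).** The most likely failure is a mismatch of rates. The donor-stabilised 3-ethoxycyclobutenone may open only at temperatures at which the product's ortho-hydroxybenzyl methyl ether begins to lose methanol. In addition, each substrate carries two ketene precursors, so acylation of a product phenol by a second vinylketene would cross-link molecules instead of closing rings. The fallback uses only known reaction types; it sets out from 19 and returns to the route at 21.
- Commercial 1-(2,4,6-trihydroxyphenyl)butan-1-one F1 is condensed with half an equivalent of formaldehyde under dilute acid to 3,3'-methylenebis(2,4,6-trihydroxybutyrophenone) F2 (methylene bridging of acylphloroglucinols).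
- A twofold Mannich reaction with dimethyl(methylene)ammonium iodide at the one remaining C–H of each ring gives bis[3-butanoyl-5-(dimethylaminomethyl)-2,4,6-trihydroxyphenyl]methane F3.
- Heating F3 with 19 expels dimethylamine, and the quinone methides are captured as in step 9 to give 21.
- The price is that the positional control of the annulation is lost and oligomers from F1 must be separated.

**Step 1.** The amine can divert the half-reacted acid chloride into intramolecular O-acylation (a chloro enol lactone) or catalyse ketene oligomerisation before the alkyne is met. The fallback sets out from 1 and returns at 4. α-Bromination of 1 (Hell–Volhard–Zelinsky conditions on the acid chloride) gives 2,4-dibromopentanedioyl dichloride F4. Reductive dehalogenation of F4 with activated zinc in ether, in the presence of 2, generates the ketene units of 3 without any amine.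

**Step 7.** Ionisation of the benzylic methyl ether by the boron halide may outrun ethyl cleavage and lead to quinone methide oligomers, or silyl groups may be lost early. The fallback sets out from 16 and returns at 21, with the ethyl groups carried to the end. Treating 16 with 19 and fluoride as in step 9 gives 6,6'-di-O-ethyl dryocrassin ABBA F5. The two ethyl ethers are then cleaved with BBr3 at low temperature, at a stage where no benzylic C–O bond remains. This moves the risk to exposure of the bridges to a strong Lewis acid.

**Step 9.** Under basic fluoride the finished bridges may reopen and exchange partners, or the quinone methide may dimerise before 19 reaches it. The fallback sets out from 17 and returns at 21, with C–C bond formation placed before deprotection. BF3·OEt2 in CH2Cl2 at low temperature ionises the benzylic ether of 17 in the presence of 19 (acid-promoted benzylation of a 1,3-dicarbonyl compound) to give the tetrasilyl ether of the target, F6. Buffered fluoride (Bu4NF with acetic acid) then removes the silyl groups when no quinone methide precursor is left.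

**Step 6.** The hindered aryllithium, flanked by OEt and OSi(i-Pr)3, may add slowly to the amide, and warming would allow silyl migration from oxygen to carbon or protonation. The fallback sets out from 13 and returns at 16. The dilithio species 15 is quenched at –78 °C with butanal, a small and fast electrophile, to give the bis(carbinol) F7 (two carbinol centres, diastereomer mixture of no consequence). F7 is oxidised with Dess–Martin periodinane to 16.

## Further compounds

F1 | step 3 | 1-(2,4,6-trihydroxyphenyl)butan-1-one | CCCC(=O)c1c(O)cc(O)cc1O
F2 | step 3 | 3,3'-methylenebis(2,4,6-trihydroxybutyrophenone) | CCCC(=O)c1c(O)cc(O)c(Cc2c(O)cc(O)c(C(=O)CCC)c2O)c1O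
F3 | step 3 | bis[3-butanoyl-5-(dimethylaminomethyl)-2,4,6-trihydroxyphenyl]methane | CCCC(=O)c1c(O)c(CN(C)C)c(O)c(Cc2c(O)c(CN(C)C)c(O)c(C(=O)CCC)c2O)c1O
F4 | step 1 | 2,4-dibromopentanedioyl dichloride (diastereomer mixture) | O=C(Cl)C(Br)CC(Br)C(Cl)=O
F5 | step 7 | 6,6'-di-O-ethyl dryocrassin ABBA (ethyl on the ring B oxygen between central CH2 and butyryl) | CCCC(=O)c1c(O)c(CC2=C(O)C(C)(C)C(=O)C(C(C)=O)=C2O)c(O)c(Cc2c(O)c(CC3=C(O)C(C)(C)C(=O)C(C(C)=O)=C3O)c(O)c(C(=O)CCC)c2OCC)c1OCC
F6 | step 9 | dryocrassin ABBA 2,2'-bis(tert-butyldimethylsilyl) 4,4'-bis(triisopropylsilyl) ether (ring B oxygens) | CCCC(=O)c1c(O[Si](C(C)C)(C(C)C)C(C)C)c(CC2=C(O)C(C)(C)C(=O)C(C(C)=O)=C2O)c(O[Si](C)(C)C(C)(C)C)c(Cc2c(O[Si](C)(C)C(C)(C)C)c(CC3=C(O)C(C)(C)C(=O)C(C(C)=O)=C3O)c(O[Si](C(C)C)(C(C)C)C(C)C)c(C(=O)CCC)c2O)c1O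
F7 | step 6 | bis[2-(tert-butyldimethylsilyloxy)-6-ethoxy-5-(1-hydroxybutyl)-3-(methoxymethyl)-4-(triisopropylsilyloxy)phenyl]methane (diastereomer mixture) | CCCC(O)c1c(OCC)c(Cc2c(OCC)c(C(O)CCC)c(O[Si](C(C)C)(C(C)C)C(C)C)c(COC)c2O[Si](C)(C)C(C)(C)C)c(O[Si](C)(C)C(C)(C)C)c(COC)c1O[Si](C(C)C)(C(C)C)C(C)C
A1 | alternative 1 | hexa-O-methyl dryocrassin ABBA | CCCC(=O)c1c(OC)c(CC2=C(O)C(C)(C)C(=O)C(C(C)=O)=C2O)c(OC)c(Cc2c(OC)c(CC3=C(O)C(C)(C)C(=O)C(C(C)=O)=C3O)c(OC)c(C(=O)CCC)c2OC)c1OC
A2 | alternative 1 | isopropenyl acetate | CC(=C)OC(C)=O
A3 | alternative 1 | bis(3,3-dimethyl-2,4,6-trioxotetrahydropyran-5-ylmethyl) derivative of the hexa-O-methyl BB core (stereocentres unassigned) | CCCC(=O)c1c(OC)c(CC2C(=O)OC(=O)C(C)(C)C2=O)c(OC)c(Cc2c(OC)c(CC3C(=O)OC(=O)C(C)(C)C3=O)c(OC)c(C(=O)CCC)c2OC)c1OC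
A4 | alternative 2 | hexa-O-methyl tetramer with rings A as ethyl silyl bis(enol ether) dienones lacking acetyl | CCCC(=O)c1c(OC)c(CC2=C(OCC)C(C)(C)C(=O)C=C2O[Si](C(C)C)(C(C)C)C(C)C)c(OC)c(Cc2c(OC)c(CC3=C(OCC)C(C)(C)C(=O)C=C3O[Si](C(C)C)(C(C)C)C(C)C)c(OC)c(C(=O)CCC)c2OC)c1OC
A5 | alternative 2 | (triisopropylsiloxy)ethyne | C#CO[Si](C(C)C)(C(C)C)C(C)C
A6 | alternative 2 | bis(3-ethoxy-4,4-dimethyl-2-oxocyclobut-3-enylmethyl... written out: hexa-O-methyl BB core carrying a 3-ethoxy-4,4-dimethylcyclobut-2-en-1-one-2-ylmethyl group on each outer carbon | CCCC(=O)c1c(OC)c(CC2=C(OCC)C(C)(C)C2=O)c(OC)c(Cc2c(OC)c(CC3=C(OCC)C(C)(C)C3=O)c(OC)c(C(=O)CCC)c2OC)c1OC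
A7 | alternative 3 | BB core tetramethyl ether | CCCC(=O)c1c(OC)cc(OC)c(Cc2c(OC)cc(OC)c(C(=O)CCC)c2O)c1O
A8 | alternative 3 | butanoic acid | CCCC(=O)O
A9 | alternative 3 | methylenebis[3,5-dimethoxy-6-(trimethylsilyl)-2,1-phenylene] bis(trifluoromethanesulfonate) | C[Si](C)(C)c1c(OC)cc(OC)c(Cc2c(OC)cc(OC)c([Si](C)(C)C)c2OS(=O)(=O)C(F)(F)F)c1OS(=O)(=O)C(F)(F)F
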